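**Retrosynthetic overview**

The target is a 2-aryl-5-methoxy-7-methyl-1,4-naphthoquinone. The last disconnection cuts both bonds from the benzo ring (ring A) to the quinone ring (C8a–C1 and C4a–C4), giving 3-methoxy-5-methylbenzyne and a 4-naphthyl-2-siloxyfuran, a temporary ring that already holds C1–C4 and both quinone oxygens at the butenolide oxidation level.
Enabling feature: the methoxy group on C5, the carbon next to ring-fusion atom C4a, lies beside the aryne triple bond (C4a≡C8a) and polarises it. The nucleophilic furan C5 (neighbour of the aryl-bearing carbon; it becomes C1) therefore bonds to C8a and the siloxy carbon (it becomes C4, next to C3–H) bonds to C4a; bridge opening, desilylation and air oxidation then give the quinone ring.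
The naphthyl half is made earlier by the same logic: 4-(benzyloxy)-3-methoxybenzyne plus 3-bromo-4-methyl-2-siloxyfuran closes its second ring with O1 silylated, O4 free (then methylated) and bromine on C2. Silyl-to-benzyl exchange, Negishi coupling with 4-bromofuran-2(5H)-one and enol silylation then give the key-step furan.
Order of ring formation: benzene ring of the naphthyl half (bought) → its second ring (step 3) → furanone ring attached and turned into the furan (steps 6, 7) → ring A brought in as the aryne while the quinone ring closes last (step 10); hydrogenolysis of two benzyl ethers ends the route.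

Key step: step 10

Assumption: the target SMILES has no stereodescriptor, so the biaryl axis is treated as configurationally undefined and no stereocontrol is planned; 4-methylfuran-2(5H)-one, 1-(benzyloxy)-4-bromo-2-methoxybenzene, 4-bromofuran-2(5H)-one and 2-methoxy-4-methylphenol are taken as commercial.

**Route**

Step 1
Reactants: 1 4-methylfuran-2(5H)-one
Product: 3 3-bromo-4-methylfuran-2(5H)-one, via dibromolactone 2 (not isolated)
Conditions: Br2, CH2Cl2, 0 °C → rt; then Et3N, 0 °C
Reagents that add atoms: bromine, BrBr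
Why: Anti addition of bromine to the butenolide alkene followed by amine-induced loss of HBr through the acidic α-hydrogen (bromination–dehydrobromination) should give the α-bromobutenolide as the conjugated elimination product.

Step 2
Reactants: 3 3-bromo-4-methylfuran-2(5H)-one
Product: 4 3-bromo-4-methyl-2-[(triisopropylsilyl)oxy]furan
Conditions: i-Pr3SiOTf, Et3N, CH2Cl2, 0 °C
Reagents that add atoms: triisopropylsilyl trifluoromethanesulfonate, CC(C)[Si](C(C)C)(C(C)C)OS(=O)(=O)C(F)(F)F
Why: Soft enolisation of the butenolide at C5 and O-silylation (silyl dienol ether formation) should give the aromatic 2-siloxyfuran.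

Step 3
Reactants: 4 3-bromo-4-methyl-2-[(triisopropylsilyl)oxy]furan; 5 1-(benzyloxy)-4-bromo-2-methoxybenzene
Product: 9 6-(benzyloxy)-3-bromo-5-methoxy-2-methyl-4-[(triisopropylsilyl)oxy]naphthalen-1-ol, via aryllithium 6 (not isolated), via aryne 7 (not isolated), via cycloadduct 8 (not isolated)
Conditions: lithium 2,2,6,6-tetramethylpiperidide (LiTMP), THF, −78 °C; then 4 (excess), −78 °C → rt; aq NH4Cl; silica gel, CH2Cl2
Reagents that add atoms: none
Why: Deprotonation of 5 between OMe and Br, loss of LiBr on warming and aryne Diels–Alder reaction with the siloxyfuran should give the bridged silyl ketal, in which the methoxy group beside the triple bond sends the nucleophilic furan C5 to the remote aryne carbon, and opening of the oxygen bridge at the ketal carbon should keep the bulky silyl group on the oxygen peri to OMe and leave the para oxygen as a free OH.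

Step 4
Reactants: 9 6-(benzyloxy)-3-bromo-5-methoxy-2-methyl-4-[(triisopropylsilyl)oxy]naphthalen-1-ol
Product: 10 {[7-(benzyloxy)-2-bromo-4,8-dimethoxy-3-methylnaphthalen-1-yl]oxy}triisopropylsilane
Conditions: MeI, K2CO3, acetone, 40 °C
Reagents that add atoms: iodomethane, IC
Why: Williamson ether synthesis on the only free phenol should fix the methyl ether at O4, and the hindered triisopropylsilyl ether should survive carbonate in acetone.

Step 5
Reactants: 10 {[7-(benzyloxy)-2-bromo-4,8-dimethoxy-3-methylnaphthalen-1-yl]oxy}triisopropylsilane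
Product: 12 1,7-bis(benzyloxy)-2-bromo-4,8-dimethoxy-3-methylnaphthalene, via naphtholate 11 (not isolated)
Conditions: Bu4NF, THF, 0 °C, argon; then BnBr, rt
Reagents that add atoms: benzyl bromide, BrCc1ccccc1
Why: Fluoride cleaves the aryl silyl ether and the tetrabutylammonium naphtholate is O-benzylated in the same flask (desilylation then Williamson ether synthesis), so the air-sensitive 4-methoxy-1-naphthol is never handled.

Step 6
Reactants: 12 1,7-bis(benzyloxy)-2-bromo-4,8-dimethoxy-3-methylnaphthalene; 13 4-bromofuran-2(5H)-one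
Product: 16 4-[1,7-bis(benzyloxy)-4,8-dimethoxy-3-methylnaphthalen-2-yl]furan-2(5H)-one, via aryllithium 14 (not isolated), via arylzinc chloride 15 (not isolated)
Conditions: n-BuLi, THF, −78 °C; ZnCl2, −78 °C → rt; then 13, Pd2(dba)3 (cat.), SPhos (cat.), THF, 50 °C
Reagents that add atoms: none
Why: Bromine–lithium exchange, transmetalation to zinc and Negishi coupling with the β-bromobutenolide should join the doubly ortho-substituted naphthyl group to C4 of the lactone, because the arylzinc tolerates the lactone and its acidic γ-hydrogens and a bulky biarylphosphine supports hindered couplings.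

Step 7
Reactants: 16 4-[1,7-bis(benzyloxy)-4,8-dimethoxy-3-methylnaphthalen-2-yl]furan-2(5H)-one
Product: 17 {[4-(1,7-bis(benzyloxy)-4,8-dimethoxy-3-methylnaphthalen-2-yl)furan-2-yl]oxy}(tert-butyl)dimethylsilane
Conditions: t-BuMe2SiOTf, Et3N, CH2Cl2, 0 °C
Reagents that add atoms: tert-butyldimethylsilyl trifluoromethanesulfonate, CC(C)(C)[Si](C)(C)OS(=O)(=O)C(F)(F)F
Why: Soft enolisation and O-silylation of the butenolide (silyl dienol ether formation) should give the 4-aryl-2-siloxyfuran, the diene of the key step.

Step 8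
Reactants: 18 2-methoxy-4-methylphenol (creosol)
Product: 19 2-iodo-6-methoxy-4-methylphenol
Conditions: I2, NaHCO3, THF/H2O, 0 °C → rt
Reagents that add atoms: iodine, [I][I]
Why: Electrophilic aromatic iodination of the phenoxide should go ortho to the hydroxyl group, since the para position is blocked by the methyl group and the other ortho position by OMe.

Step 9
Reactants: 19 2-iodo-6-methoxy-4-methylphenol
Product: 20 2-iodo-6-methoxy-4-methylphenyl trifluoromethanesulfonate
Conditions: Tf2O, pyridine, CH2Cl2, 0 °C
Reagents that add atoms: trifluoromethanesulfonic anhydride, O=S(=O)(OS(=O)(=O)C(F)(F)F)C(F)(F)F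
Why: O-Sulfonylation of the phenol gives the 2-iodoaryl triflate, a standard precursor that releases the aryne at −78 °C on halogen–lithium exchange.

Step 10
Reactants: 17 {[4-(1,7-bis(benzyloxy)-4,8-dimethoxy-3-methylnaphthalen-2-yl)furan-2-yl]oxy}(tert-butyl)dimethylsilane; 20 2-iodo-6-methoxy-4-methylphenyl trifluoromethanesulfonate
Product: 25 2-[1,7-bis(benzyloxy)-4,8-dimethoxy-3-methylnaphthalen-2-yl]-5-methoxy-7-methylnaphthalene-1,4-dione, via aryne 21 (not isolated), via cycloadduct 22 (not isolated), via siloxynaphthol 23 (not isolated), via hydroquinone 24 (not isolated)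
Conditions: n-BuLi (slow addition to 17 and 20), THF, −78 °C; then Bu4NF, AcOH, −78 → 0 °C; then air, rt
Reagents that add atoms: none
Why: Iodine–lithium exchange on 20 and loss of LiOTf release aryne 21 at −78 °C, which the electron-rich diene of siloxyfuran 17 takes up in a polar, asynchronous [4+2] cycloaddition (aryne Diels–Alder reaction) before any phenoxide exists in the flask. The closest known reaction type is the cycloaddition of 3-alkoxybenzynes, made from 2-iodoaryl triflates and n-BuLi, with 2-methoxyfuran, whose bridged ketal opens by itself to a 4-alkoxy-1-naphthol. The quinone ring closes as the six-membered carbocycle of the 7-oxabicyclo[2.2.1]heptadiene 22 by a [4+2] ring closure that forms C8a–C1 and C4a–C4 together; the oxygen bridge then breaks at the siloxy ketal carbon to give 23, buffered fluoride frees hydroquinone 24 and oxygen dehydrogenates it, so that the furan oxygen and the former lactone oxygen end as the C1 and C4 carbonyl groups. No stereocentre has to be controlled, since the two bridgehead centres of 22 vanish on ring opening and the target has none. The step needs regioselectivity, and the methoxy group beside the triple bond secures it: it makes the remote aryne carbon (later C8a) the electrophilic end, which bonds to the nucleophilic furan C5 next to the naphthyl-bearing carbon, while the siloxy-bearing C2 bonds to the aryne carbon ortho to OMe (later C4a), so that the aryl group ends at C2 and the CH at C3. Chemoselectivity for the furan over the alkoxynaphthalene ring and over butyllithium addition should follow from the high diene reactivity of the siloxyfuran and the slow addition of the base.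

Step 11
Reactants: 25 2-[1,7-bis(benzyloxy)-4,8-dimethoxy-3-methylnaphthalen-2-yl]-5-methoxy-7-methylnaphthalene-1,4-dione
Product: 27 burmanin C [2-(1,7-dihydroxy-4,8-dimethoxy-3-methylnaphthalen-2-yl)-5-methoxy-7-methylnaphthalene-1,4-dione], via debenzylated hydroquinone 26 (not isolated)
Conditions: H2 (1 atm), palladium on carbon (Pd/C), EtOAc/MeOH, rt; filter; then air, rt
Reagents that add atoms: none
Why: Hydrogenolysis should cleave both benzyl ethers while the quinone is held as its non-electrophilic hydroquinone, and air then restores the quinone under neutral conditions (hydrogenolysis then autoxidation), with the methyl ethers and the biaryl bond untouched.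

**Compound list**

1 | 4-methylfuran-2(5H)-one | CC1=CC(=O)OC1 | starting material
2 | trans-3,4-dibromo-4-methyldihydrofuran-2(3H)-one (racemic, not isolated) | C[C@]1(Br)COC(=O)[C@@H]1Br | intermediate
3 | 3-bromo-4-methylfuran-2(5H)-one | CC1=C(Br)C(=O)OC1 | intermediate
4 | 3-bromo-4-methyl-2-[(triisopropylsilyl)oxy]furan | Cc1coc(O[Si](C(C)C)(C(C)C)C(C)C)c1Br | intermediate
5 | 1-(benzyloxy)-4-bromo-2-methoxybenzene | COc1cc(Br)ccc1OCc1ccccc1 | starting material
6 | [3-(benzyloxy)-6-bromo-2-methoxyphenyl]lithium (not isolated) | COc1c([Li])c(Br)ccc1OCc1ccccc1 | intermediate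
7 | 4-(benzyloxy)-3-methoxybenzyne, 1-(benzyloxy)-3,4-didehydro-2-methoxybenzene (not isolated) | COC1=C(OCc2ccccc2)C=CC#C1 | intermediate
8 | 7-(benzyloxy)-2-bromo-8-methoxy-3-methyl-1-[(triisopropylsilyl)oxy]-1,4-dihydro-1,4-epoxynaphthalene (racemic, not isolated) | COc1c(OCc2ccccc2)ccc2c1[C@@]1(O[Si](C(C)C)(C(C)C)C(C)C)O[C@@H]2C(C)=C1Br | intermediate
9 | 6-(benzyloxy)-3-bromo-5-methoxy-2-methyl-4-[(triisopropylsilyl)oxy]naphthalen-1-ol | Cc1c(O)c2ccc(OCc3ccccc3)c(OC)c2c(O[Si](C(C)C)(C(C)C)C(C)C)c1Br | intermediate
10 | {[7-(benzyloxy)-2-bromo-4,8-dimethoxy-3-methylnaphthalen-1-yl]oxy}triisopropylsilane | Cc1c(OC)c2ccc(OCc3ccccc3)c(OC)c2c(O[Si](C(C)C)(C(C)C)C(C)C)c1Br | intermediate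
11 | tetrabutylammonium 7-(benzyloxy)-2-bromo-4,8-dimethoxy-3-methylnaphthalen-1-olate (not isolated) | CCCC[N+](CCCC)(CCCC)CCCC.Cc1c(OC)c2ccc(OCc3ccccc3)c(OC)c2c([O-])c1Br | intermediate
12 | 1,7-bis(benzyloxy)-2-bromo-4,8-dimethoxy-3-methylnaphthalene | Cc1c(OC)c2ccc(OCc3ccccc3)c(OC)c2c(OCc2ccccc2)c1Br | intermediate
13 | 4-bromofuran-2(5H)-one | O=C1OCC(Br)=C1 | starting material
14 | [1,7-bis(benzyloxy)-4,8-dimethoxy-3-methylnaphthalen-2-yl]lithium (not isolated) | [Li]c1c(C)c(OC)c2ccc(OCc3ccccc3)c(OC)c2c1OCc1ccccc1 | intermediate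
15 | [1,7-bis(benzyloxy)-4,8-dimethoxy-3-methylnaphthalen-2-yl]zinc chloride (not isolated) | Cl[Zn]c1c(C)c(OC)c2ccc(OCc3ccccc3)c(OC)c2c1OCc1ccccc1 | intermediate
16 | 4-[1,7-bis(benzyloxy)-4,8-dimethoxy-3-methylnaphthalen-2-yl]furan-2(5H)-one | O=C1OCC(c2c(C)c(OC)c3ccc(OCc4ccccc4)c(OC)c3c2OCc2ccccc2)=C1 | intermediate
17 | {[4-(1,7-bis(benzyloxy)-4,8-dimethoxy-3-methylnaphthalen-2-yl)furan-2-yl]oxy}(tert-butyl)dimethylsilane | CC(C)(C)[Si](C)(C)Oc1cc(-c2c(C)c(OC)c3ccc(OCc4ccccc4)c(OC)c3c2OCc2ccccc2)co1 | intermediate
18 | 2-methoxy-4-methylphenol (creosol) | COc1cc(C)ccc1O | starting material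
19 | 2-iodo-6-methoxy-4-methylphenol | COc1cc(C)cc(I)c1O | intermediate
20 | 2-iodo-6-methoxy-4-methylphenyl trifluoromethanesulfonate | COc1cc(C)cc(I)c1OS(=O)(=O)C(F)(F)F | intermediate
21 | 3-methoxy-5-methylbenzyne, 1,2-didehydro-3-methoxy-5-methylbenzene (not isolated) | COC1=CC(C)=CC#C1 | intermediate
22 | 2-[1,7-bis(benzyloxy)-4,8-dimethoxy-3-methylnaphthalen-2-yl]-4-[(tert-butyldimethylsilyl)oxy]-5-methoxy-7-methyl-1,4-dihydro-1,4-epoxynaphthalene (racemic, not isolated) | COc1cc(C)cc2c1[C@@]1(O[Si](C)(C)C(C)(C)C)O[C@@H]2C(c2c(C)c(OC)c3ccc(OCc4ccccc4)c(OC)c3c2OCc2ccccc2)=C1 | intermediate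
23 | 2-[1,7-bis(benzyloxy)-4,8-dimethoxy-3-methylnaphthalen-2-yl]-4-[(tert-butyldimethylsilyl)oxy]-5-methoxy-7-methylnaphthalen-1-ol (not isolated) | COc1cc(C)cc2c(O)c(-c3c(C)c(OC)c4ccc(OCc5ccccc5)c(OC)c4c3OCc3ccccc3)cc(O[Si](C)(C)C(C)(C)C)c12 | intermediate
24 | 2-[1,7-bis(benzyloxy)-4,8-dimethoxy-3-methylnaphthalen-2-yl]-5-methoxy-7-methylnaphthalene-1,4-diol (not isolated) | COc1cc(C)cc2c(O)c(-c3c(C)c(OC)c4ccc(OCc5ccccc5)c(OC)c4c3OCc3ccccc3)cc(O)c12 | intermediate
25 | 2-[1,7-bis(benzyloxy)-4,8-dimethoxy-3-methylnaphthalen-2-yl]-5-methoxy-7-methylnaphthalene-1,4-dione | COc1cc(C)cc2c1C(=O)C=C(c1c(C)c(OC)c3ccc(OCc4ccccc4)c(OC)c3c1OCc1ccccc1)C2=O | intermediate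
26 | 2-(1,7-dihydroxy-4,8-dimethoxy-3-methylnaphthalen-2-yl)-5-methoxy-7-methylnaphthalene-1,4-diol (not isolated) | COc1cc(C)cc2c(O)c(-c3c(C)c(OC)c4ccc(O)c(OC)c4c3O)cc(O)c12 | intermediate
27 | burmanin C, 2-(1,7-dihydroxy-4,8-dimethoxy-3-methylnaphthalen-2-yl)-5-methoxy-7-methylnaphthalene-1,4-dione | COc1cc(C)cc2c1C(=O)C=C(c1c(C)c(OC)c3ccc(O)c(OC)c3c1O)C2=O | target

**Step count and risks**

Total step count: 11. Longest linear sequence: 9 steps (steps 1, 2, 3, 4, 5, 6, 7, 10, 11); steps 8 and 9 form the side branch.

Steps most likely to fail: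

1. Step 10. The cycloaddition takes place beside a doubly ortho-substituted naphthyl group and may be slow enough for butyllithium addition to the aryne, or aryne attack on the alkoxynaphthalene, to compete; regiocontrol could also erode. The fallback is a Dötz benzannulation, which still closes the quinone ring last, and it sets out from 12. Bromine–lithium exchange (n-BuLi, THF, −78 °C) and DMF should give 1,7-bis(benzyloxy)-4,8-dimethoxy-3-methylnaphthalene-2-carbaldehyde F1. Seyferth–Gilbert homologation with dimethyl (1-diazo-2-oxopropyl)phosphonate (K2CO3, MeOH) should turn it into 1,7-bis(benzyloxy)-2-ethynyl-4,8-dimethoxy-3-methylnaphthalene F2. The carbene complex pentacarbonyl[methoxy(2-methoxy-4-methylphenyl)methylidene]chromium F3 would be made from commercial 1-bromo-2-methoxy-4-methylbenzene (n-BuLi; Cr(CO)6; Me3OBF4). Heating F2 and F3 in THF at 60 °C, then air in MeCN for demetalation, should give 2-[1,7-bis(benzyloxy)-4,8-dimethoxy-3-methylnaphthalen-2-yl]-4,5-dimethoxy-7-methylnaphthalen-1-ol F4; the large alkyne substituent ends next to the new hydroxyl group and the ring closes onto the only free ortho position of the carbene aryl group. PhI(OAc)2 in MeCN/H2O at 0 °C should oxidise the free 4-methoxy-1-naphthol to the quinone, and the fallback comes back to the route at 25.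

2. Step 3. The lithiated arene or the amide base may add to the aryne, or exchange with the bromine of the furan, faster than the cycloaddition occurs; silyl transfer during opening of the bridged ketal would also blur the difference between the two oxygens. The fallback separates the metalation from the aryne release and sets out from 5. LiTMP in THF at −78 °C followed by I2 should give 1-(benzyloxy)-4-bromo-3-iodo-2-methoxybenzene F5. Iodine–magnesium exchange with i-PrMgCl·LiCl at −78 °C in the presence of 4, then warming, releases the same aryne from an arylmagnesium species with no amide base or aryllithium present. The fallback comes back to the route at 9.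

3. Step 6. Transmetalation and reductive elimination at the doubly ortho-substituted arylzinc may be slow, so that protodemetalation, homocoupling or base-induced decay of the bromobutenolide take over. The fallback builds the lactone ring on the arene instead of coupling it, and it sets out from 12. n-BuLi in THF at −78 °C, then 2-[(tert-butyldimethylsilyl)oxy]-N-methoxy-N-methylacetamide (Weinreb ketone synthesis), should give 1-[1,7-bis(benzyloxy)-4,8-dimethoxy-3-methylnaphthalen-2-yl]-2-[(tert-butyldimethylsilyl)oxy]ethan-1-one F6. Bu4NF/AcOH should free 1-[1,7-bis(benzyloxy)-4,8-dimethoxy-3-methylnaphthalen-2-yl]-2-hydroxyethan-1-one F7. Ketenylidenetriphenylphosphorane (Ph3P=C=C=O) in refluxing toluene (O-acylation, then intramolecular Wittig reaction) should close the butenolide, and the fallback comes back to the route at 16.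

**Further compounds**

F1 | step 10 | 1,7-bis(benzyloxy)-4,8-dimethoxy-3-methylnaphthalene-2-carbaldehyde | O=Cc1c(C)c(OC)c2ccc(OCc3ccccc3)c(OC)c2c1OCc1ccccc1
F2 | step 10 | 1,7-bis(benzyloxy)-2-ethynyl-4,8-dimethoxy-3-methylnaphthalene | C#Cc1c(C)c(OC)c2ccc(OCc3ccccc3)c(OC)c2c1OCc1ccccc1
F3 | step 10 | pentacarbonyl[methoxy(2-methoxy-4-methylphenyl)methylidene]chromium | COC(=[Cr](=C=O)(=C=O)(=C=O)(=C=O)=C=O)c1ccc(C)cc1OC
F4 | step 10 | 2-[1,7-bis(benzyloxy)-4,8-dimethoxy-3-methylnaphthalen-2-yl]-4,5-dimethoxy-7-methylnaphthalen-1-ol | COc1cc(C)cc2c(O)c(-c3c(C)c(OC)c4ccc(OCc5ccccc5)c(OC)c4c3OCc3ccccc3)cc(OC)c12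
F5 | step 3 | 1-(benzyloxy)-4-bromo-3-iodo-2-methoxybenzene | COc1c(I)c(Br)ccc1OCc1ccccc1
F6 | step 6 | 1-[1,7-bis(benzyloxy)-4,8-dimethoxy-3-methylnaphthalen-2-yl]-2-[(tert-butyldimethylsilyl)oxy]ethan-1-one | CC(C)(C)[Si](C)(C)OCC(=O)c1c(C)c(OC)c2ccc(OCc3ccccc3)c(OC)c2c1OCc1ccccc1
F7 | step 6 | 1-[1,7-bis(benzyloxy)-4,8-dimethoxy-3-methylnaphthalen-2-yl]-2-hydroxyethan-1-one | OCC(=O)c1c(C)c(OC)c2ccc(OCc3ccccc3)c(OC)c2c1OCc1ccccc1
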